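Remark on the chemistry: the sense of induction is taken from the empirical rule for C2-symmetric diol boronic esters (an (R,R)-diol gives the (αS)-α-chloro boronic ester); followed through both homologations, the (2R,3R) target needs (1R,2R)-1,2-dicyclohexylethane-1,2-diol on boron, whereas the (S,S)-diol is mismatched with an (R)-configured boron-bearing carbon and would lead to the (2S,3S) series, so the route is written with the (R,R)-diol throughout.

## Structural features

The target is a 2,3-dihydro-1-benzofuran: benzo ring B is fused through C3a and C7a to a five-membered ring containing O1, C2 and C3. C2 carries the 3,4,5-trimethoxyphenyl ring A, C3 a methyl group, C5 an (E)-prop-1-enyl group and C6 a methoxy group. C2 and C3 are adjacent stereocentres, both R, with ring A and the methyl group trans. The fragile parts are the electron-rich (E)-propenyl styrene (acid, electrophiles, oxidants, light), the doubly benzylic-type C2–O1 ether that can ionise towards a trimethoxybenzyl cation, and the benzylic C3–H. The substitution of both arenes is easy to source; the real difficulty is absolute control of the two neighbouring centres by a method that does not rely on cationic or equilibrating conditions that endanger the alkene. The feature exploited is that C2 is a single CH carbon bonded only to C3, to C1' of ring A and to O1: it maps onto the carbon of LiCHCl2, whose two chlorides are replaced in turn by C3 and by C1' through boron-to-carbon shifts, with boron holding the place of O1. C3 (a CH bonded to methyl, C3a and C2) has the same pattern, so the same operation one carbon earlier builds it and one diol on boron dictates both centres. The O1–C7a bond is then left as the ring-closing bond, for which ring B carries an ortho chlorine.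

## Logic of the disconnections

16 to 15: the O1–C7a bond is cut. This opens the heterocycle to an acyclic secondary alcohol with an ortho-chloroarene, and both stereocentres sit outside the bond being formed. The forward step must insert palladium into an aryl chloride in the presence of the propenyl group and must eliminate reductively faster than the alkoxide undergoes β-hydride loss.

15 to 14: the C2–O bond is traced to a C2–B bond. Boron is the handle that allows C2 to be assembled by carbon–carbon bond formation. The forward oxidation must proceed with retention at C2 and must leave the alkene alone.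

14 to 10 and 13 (through 12): the C2–C3 and C2–C1' bonds are cut and C2 is traced to the carbenoid carbon derived from dichloromethane. This removes ring A and one stereocentre in a single operation and leaves a boronic ester in which only C3 is stereogenic. The forward step needs a diol on boron that decides which chloride leaves in the first shift, and a clean inversion in the second.

13 to 11: the C–Mg bond is traced to the C–Br bond of a commercial bromide; direct magnesium insertion suffices.

10 to 7 and 9 (through 8): the same tactic one carbon earlier. The C3–C3a and C3–CH3 bonds are cut, C3 again coming from dichloromethane and the methyl group from boron. The demand is that the aryl nucleophile capture the chloride 8 faster than chloride exchange can epimerise it.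

9 to 4: the C–Mg bond is traced to C–Br. The chlorine ortho to it is kept as the later electrophile for O1–C7a; it is chosen because it resists magnesium insertion and does not eliminate to a benzyne at ambient temperature.

4 to 3: the propenyl double bond is traced to a benzylic carbinol. The forward dehydration must give the conjugated (E)-alkene without oligomerising it.

3 to 2: the bond between the carbinol carbon and the ethyl group is cut, giving an aldehyde and an ethyl nucleophile.

2 to 1: the C–Br bond is cut. The forward bromination must go para to the methoxy group, which the substitution pattern of 1 ensures.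

7 to 5 and 6: the two B–O bonds are cut, giving the boronic acid and the chiral diol. The diol is released again in the oxidation of 14.

## Other disconnections considered

Alternative 1: The cut is the C3–C3a bond, with the C3 methyl traced to an ester. Methyl (2R,3R)-5-bromo-6-methoxy-2-(3,4,5-trimethoxyphenyl)-2,3-dihydro-1-benzofuran-3-carboxylate A1 would arise from (2R)-6-bromo-7-methoxy-2-(3,4,5-trimethoxyphenyl)chroman-4-one A2 with PhI(OAc)2 and H2SO4 in trimethyl orthoformate. The enol ether of A2 is iodinated at C3 and the fused aryl carbon shifts from the carbonyl carbon to C3 as the iodane departs, so the six-membered ring contracts and the old carbonyl carbon leaves the ring as the ester.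
- In its favour: the C2 centre of A2 can come from catalytic asymmetric chemistry; the trans arrangement is what the anti shift and the epimerisable ester-bearing C3 should give; no carbenoid at −100 °C and no stoichiometric auxiliary are needed; the propenyl group would be attached last at the bromide, so the fragile alkene is not carried. On these four points it is the equal or the better of the chosen plan.
- Against it here: the ester is at the wrong oxidation level, so reduction, activation and a second reduction are needed before the cross-coupling (about four steps after the key step, against two in the chosen plan). The strongly acidic medium can reversibly open the O1–C2 bond of A2 and erode the only element of absolute control. The electron-rich ring A on C2 can compete as the migrating group, or the ring can simply be dehydrogenated.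
- Comparison: mechanistically the chosen plan sets each centre by a stereospecific 1,2-shift under reagent control, whereas here C3 is relayed from C2 through a cationic rearrangement. Structurally the alternative makes the C3 substituent in a form that must be degraded; the chosen plan brings the methyl in as such.

Alternative 2: The cut runs through ring B (C3a–C7a, C6–C7 and C5–C6), so that ring B and the heterocycle form together. Irradiation of (1R,2R,5E,7E)-3-diazo-1-(ethynyloxy)-2-methyl-1-(3,4,5-trimethoxyphenyl)nona-5,7-dien-4-one A4 would trigger Wolff rearrangement to a dienylketene. The ketene adds across the tethered ynol ether, the four-membered ring opens and recloses by 6π-electrocyclisation, and tautomerisation gives the phenol (2R,3R)-3-methyl-5-[(E)-prop-1-enyl]-2-(3,4,5-trimethoxyphenyl)-2,3-dihydro-1-benzofuran-6-ol A3.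
- In its favour: the substitution pattern of ring B is fixed by the annulation without any aromatic substitution; both stereocentres are set beforehand in an acyclic tether and are not touched; only one O-methylation separates A3 from the target. On the number of steps after the key step (one against two) and on the absence of transition metals it is the better of the two.
- Against it here: A4 needs an anti stereodiad, an ynol ether and a diazo transfer, so the longest sequence would be clearly longer than the eight steps of the chosen plan. The ketene–alkyne addition has to take place across a three-atom tether, which strains the four-membered intermediate. The dienone and the propenyl styrene are both chromophores, so E/Z scrambling under irradiation is a real concern, and diazo compounds add a handling hazard.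
- Comparison: the chosen plan forms no ring in its key step but creates a stereocentre with a predictable rule. The alternative forms two rings but creates no stereocentre and moves the whole stereochemical burden into a longer precursor synthesis.

Alternative 3: The cuts are C2–C3 and O1–C2. With Cs2CO3, rac-4-bromo-5-methoxy-2-[1-(4-methylphenylsulfonyl)ethyl]phenol A6 would give an ortho-quinone methide, and a chiral sulfonium salt such as (2R,5R)-2,5-dimethyl-1-(3,4,5-trimethoxybenzyl)thiolan-1-ium tetrafluoroborate A7 (the sulfide enantiomer being chosen for the (2R,3R) series) would give the benzyl ylide. Conjugate addition of the ylide carbon to the methide carbon and displacement of the sulfide by the phenoxide would close the ring to (2R,3R)-5-bromo-6-methoxy-3-methyl-2-(3,4,5-trimethoxyphenyl)-2,3-dihydro-1-benzofuran A5; a cross-coupling at the bromide would then install the propenyl group.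
- In its favour: it is the most convergent of all the plans, one step making the ring and both stereocentres from two simple aromatic pieces. Only one step follows A5 and no cryogenic organometallic chemistry is involved. On convergence and on overall step count it is the better of the two, and the trans outcome from an anti betaine is at least the equal of the chosen plan.
- Against it here: absolute control rests on the facial selectivity of a semi-stabilised benzyl ylide towards a methyl-substituted quinone methide. Such a methide can lose its identity by proton shift from the methyl group, and its geometry is not fixed. Reversible betaine formation can also blur the selectivity, and the chiral sulfide is used stoichiometrically.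
- Comparison: the chosen plan is longer and needs −100 °C, but each centre is made by a stereospecific shift whose sense follows a general rule for the diol. In the alternative both centres depend on one less predictable addition.

Key step: step 6

## Route

Step 1
Reactants: 1 4-chloro-2-methoxybenzaldehyde
Product: 2 5-bromo-4-chloro-2-methoxybenzaldehyde
Conditions: Br2 (1.1 equiv), AcOH, 25 °C; aq Na2S2O3
Reagents that add atoms: bromine, BrBr
Why: Electrophilic aromatic bromination; the methoxy group is the strongest director and its para position (C5) is also ortho to chlorine and meta to the formyl group, while the other activated site (C3) is flanked by two substituents, so one regioisomer is expected.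

Step 2
Reactants: 2 5-bromo-4-chloro-2-methoxybenzaldehyde
Product: 3 rac-1-(5-bromo-4-chloro-2-methoxyphenyl)propan-1-ol
Conditions: EtMgBr (1.2 equiv), THF, 0 °C; aq NH4Cl
Reagents that add atoms: ethylmagnesium bromide, CC[Mg]Br
Why: Grignard 1,2-addition to the aldehyde; the aryl halides do not exchange with an alkyl Grignard reagent at 0 °C, and the carbinol centre is of no consequence because it is removed in step 3.

Step 3
Reactants: 3 rac-1-(5-bromo-4-chloro-2-methoxyphenyl)propan-1-ol
Product: 4 1-bromo-2-chloro-4-methoxy-5-[(E)-prop-1-enyl]benzene
Conditions: TsOH·H2O (5 mol%), toluene, reflux, Dean–Stark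
Reagents that add atoms: none
Why: Acid-catalysed E1 dehydration through a benzylic cation stabilised by the ortho methoxy group; under these equilibrating conditions the conjugated (E)-alkene is the thermodynamic product.

Step 4
Reactants: 5 methylboronic acid; 6 (1R,2R)-1,2-dicyclohexylethane-1,2-diol
Product: 7 (4R,5R)-4,5-dicyclohexyl-2-methyl-1,3,2-dioxaborolane
Conditions: MgSO4, Et2O, 25 °C
Reagents that add atoms: none
Why: Condensation of a boronic acid with a 1,2-diol to the five-membered cyclic boronic ester, driven by removal of water; the diol stereocentres are not involved.

Step 5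
Reactants: 7 (4R,5R)-4,5-dicyclohexyl-2-methyl-1,3,2-dioxaborolane; 4 1-bromo-2-chloro-4-methoxy-5-[(E)-prop-1-enyl]benzene
Product: 10 (4R,5R)-2-[(1R)-1-{2-chloro-4-methoxy-5-[(E)-prop-1-enyl]phenyl}ethyl]-4,5-dicyclohexyl-1,3,2-dioxaborolane, via (S)-chloroethylboronic ester 8 (not isolated), via arylmagnesium bromide 9 (not isolated)
Conditions: CH2Cl2, n-BuLi, THF, −100 °C; 7; ZnCl2, −100 → 25 °C; then 9 (from 4, Mg, LiCl, THF, 25 °C; excess over ZnCl2), −78 → 25 °C
Reagents that add atoms: dichloromethyllithium, [Li]C(Cl)Cl (generated from dichloromethane, ClCCl, and n-BuLi)
Why: Matteson homologation: LiCHCl2 adds to boron and, with ZnCl2 bridging a ring oxygen and the departing chloride, the methyl group migrates to the carbenoid carbon, the (R,R)-diol selecting the chloride that leaves so that 8 is the (S)-chloride. Aryl Grignard reagent 9 then forms a second borate and the aryl group displaces chloride by a 1,2-shift with inversion, which sets the future C3 as (R) in 10. The chloride-bearing carbon is not benzylic at this stage, which limits epimerisation.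

Step 6
Reactants: 10 (4R,5R)-2-[(1R)-1-{2-chloro-4-methoxy-5-[(E)-prop-1-enyl]phenyl}ethyl]-4,5-dicyclohexyl-1,3,2-dioxaborolane; 11 5-bromo-1,2,3-trimethoxybenzene
Product: 14 (4R,5R)-2-[(1R,2S)-2-{2-chloro-4-methoxy-5-[(E)-prop-1-enyl]phenyl}-1-(3,4,5-trimethoxyphenyl)propyl]-4,5-dicyclohexyl-1,3,2-dioxaborolane, via α-chloro boronic ester 12 (not isolated), via trimethoxyphenylmagnesium bromide 13 (not isolated)
Conditions: CH2Cl2, n-BuLi, THF, −100 °C; 10; ZnCl2, −100 → 25 °C, 16 h; then 13 (from 11, Mg, THF; excess over ZnCl2), −78 → 25 °C
Reagents that add atoms: dichloromethyllithium, [Li]C(Cl)Cl (generated from dichloromethane, ClCCl, and n-BuLi)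
Why: LiCHCl2 adds to the trigonal boron of 10 to give a tetracoordinate borate; on warming with ZnCl2 the benzylic C3 carbon migrates from boron to the carbenoid carbon with retention at C3, forming C2–C3 and expelling one chloride to give 12. The C2-symmetric (R,R)-diol is the controlling element for the new centre: zinc binds the ring oxygen on the face not shielded by the neighbouring cyclohexyl group and bridges to one chlorine while the other turns away from the zinc halide, so only one diastereotopic chloride leaves and C2 of 12 is (S) whatever the configuration at C3. Aryl Grignard reagent 13 then forms a second borate and the trimethoxyphenyl group shifts to C2 anti to the remaining chloride, forming C2–C1' with inversion, so that C2 in 14 has the arrangement that becomes (2R) once boron is exchanged for oxygen. The closest known reaction type is the Matteson homologation of chiral diol boronic esters with LiCHCl2 followed by Grignard displacement of the α-chloride, which is established for secondary alkyl migrating groups. No ring is closed in this step. The selectivities needed are attack at boron in preference to deprotonation of the benzylic C3–H or reaction at the aryl chloride and the propenyl group, and a single sense of chloride loss; the Lewis acidity of boron at −100 °C secures the first and the diol the second. ZnCl2 also ties up free chloride, which would otherwise epimerise 12 by exchange, and 12 is not a benzylic chloride, so ionisation at C2 is not expected. C2 thus comes from dichloromethane with boron as the placeholder for O1.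

Step 7
Reactants: 14 (4R,5R)-2-[(1R,2S)-2-{2-chloro-4-methoxy-5-[(E)-prop-1-enyl]phenyl}-1-(3,4,5-trimethoxyphenyl)propyl]-4,5-dicyclohexyl-1,3,2-dioxaborolane
Product: 15 (1R,2R)-2-{2-chloro-4-methoxy-5-[(E)-prop-1-enyl]phenyl}-1-(3,4,5-trimethoxyphenyl)propan-1-ol
Conditions: 30% H2O2, 2 M NaOH, THF, 0 → 25 °C
Reagents that add atoms: hydrogen peroxide, OO
Why: Oxidation of the C–B bond: hydroperoxide adds to boron and C2 shifts from boron to oxygen with retention, while the nucleophilic peroxide leaves the electron-rich alkene alone and diol 6 is released for recovery. The change of the C3 descriptor from S in 14 to R in 15 is a priority effect only; no bond at C3 is touched.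

Step 8
Reactants: 15 (1R,2R)-2-{2-chloro-4-methoxy-5-[(E)-prop-1-enyl]phenyl}-1-(3,4,5-trimethoxyphenyl)propan-1-ol
Product: 16 (2R,3R)-6-methoxy-3-methyl-5-[(E)-prop-1-enyl]-2-(3,4,5-trimethoxyphenyl)-2,3-dihydro-1-benzofuran
Conditions: Pd(OAc)2 (5 mol%), rac-2-(di-tert-butylphosphino)-1,1'-binaphthyl (6 mol%), Cs2CO3 (1.5 equiv), toluene, 80 °C
Reagents that add atoms: none
Why: Palladium-catalysed intramolecular aryl etherification (Buchwald–Hartwig type): zerovalent palladium formed in the flask from the divalent palladium salt inserts into the C–Cl bond, the alkoxide binds, and reductive elimination forms O1–C7a and the five-membered ring. The bulky, electron-rich biaryl phosphine speeds reductive elimination relative to β-hydride loss, and neither stereocentre takes part in bond formation, so the trans (2R,3R) arrangement is kept.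

## Compound list

1 | 4-chloro-2-methoxybenzaldehyde | COc1cc(Cl)ccc1C=O | starting material
2 | 5-bromo-4-chloro-2-methoxybenzaldehyde | COc1cc(Cl)c(Br)cc1C=O | intermediate
3 | rac-1-(5-bromo-4-chloro-2-methoxyphenyl)propan-1-ol | CCC(O)c1cc(Br)c(Cl)cc1OC | intermediate
4 | 1-bromo-2-chloro-4-methoxy-5-[(E)-prop-1-enyl]benzene | C/C=C/c1cc(Br)c(Cl)cc1OC | intermediate
5 | methylboronic acid | CB(O)O | starting material
6 | (1R,2R)-1,2-dicyclohexylethane-1,2-diol | O[C@H](C1CCCCC1)[C@H](O)C1CCCCC1 | starting material
7 | (4R,5R)-4,5-dicyclohexyl-2-methyl-1,3,2-dioxaborolane | CB1O[C@H](C2CCCCC2)[C@@H](C2CCCCC2)O1 | intermediate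
8 | (4R,5R)-2-[(1S)-1-chloroethyl]-4,5-dicyclohexyl-1,3,2-dioxaborolane | C[C@@H](Cl)B1O[C@H](C2CCCCC2)[C@@H](C2CCCCC2)O1 | intermediate (not isolated)
9 | {2-chloro-4-methoxy-5-[(E)-prop-1-enyl]phenyl}magnesium bromide | C/C=C/c1cc([Mg]Br)c(Cl)cc1OC | intermediate (not isolated)
10 | (4R,5R)-2-[(1R)-1-{2-chloro-4-methoxy-5-[(E)-prop-1-enyl]phenyl}ethyl]-4,5-dicyclohexyl-1,3,2-dioxaborolane | B1([C@@H](c2cc(/C=C/C)c(OC)cc2Cl)C)O[C@H](C2CCCCC2)[C@@H](C2CCCCC2)O1 | intermediate
11 | 5-bromo-1,2,3-trimethoxybenzene | COc1cc(Br)cc(OC)c1OC | starting material
12 | (4R,5R)-2-[(1S,2R)-1-chloro-2-{2-chloro-4-methoxy-5-[(E)-prop-1-enyl]phenyl}propyl]-4,5-dicyclohexyl-1,3,2-dioxaborolane | B1([C@H](Cl)[C@@H](c2cc(/C=C/C)c(OC)cc2Cl)C)O[C@H](C2CCCCC2)[C@@H](C2CCCCC2)O1 | intermediate (not isolated)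
13 | (3,4,5-trimethoxyphenyl)magnesium bromide | Br[Mg]c1cc(OC)c(OC)c(OC)c1 | intermediate (not isolated)
14 | (4R,5R)-2-[(1R,2S)-2-{2-chloro-4-methoxy-5-[(E)-prop-1-enyl]phenyl}-1-(3,4,5-trimethoxyphenyl)propyl]-4,5-dicyclohexyl-1,3,2-dioxaborolane | B1([C@@H](c2cc(OC)c(OC)c(OC)c2)[C@@H](c2cc(/C=C/C)c(OC)cc2Cl)C)O[C@H](C2CCCCC2)[C@@H](C2CCCCC2)O1 | intermediate
15 | (1R,2R)-2-{2-chloro-4-methoxy-5-[(E)-prop-1-enyl]phenyl}-1-(3,4,5-trimethoxyphenyl)propan-1-ol | O[C@@H](c1cc(OC)c(OC)c(OC)c1)[C@@H](c1cc(/C=C/C)c(OC)cc1Cl)C | intermediate
16 | (2R,3R)-6-methoxy-3-methyl-5-[(E)-prop-1-enyl]-2-(3,4,5-trimethoxyphenyl)-2,3-dihydro-1-benzofuran | C/C=C/c1cc2c(cc1OC)O[C@@H](c1cc(OC)c(OC)c(OC)c1)[C@@H]2C | target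

## Step count and least certain steps

Total step count: 8. Longest linear sequence: 7 steps (steps 1, 2, 3, 5, 6, 7, 8); step 4 is a one-step side branch.

**Step 6 (key step).** The most likely failure is slow capture of the hindered chloride 12 by 13. The second borate must form next to a branched benzylic carbon, and the zinc halide in the pot diverts part of the Grignard reagent. Chloride exchange at C2 (loss of diastereomeric purity) or elimination could then compete with the aryl shift.

Fallback, setting out from 12 and returning at 15: crude 12 is oxidised at boron with H2O2 in pH 7 phosphate buffer and THF at 0 °C, the chlorohydrin collapsing to (2R)-2-{2-chloro-4-methoxy-5-[(E)-prop-1-enyl]phenyl}propanal F1. Addition of 13 at −78 °C gives (2R)-2-{2-chloro-4-methoxy-5-[(E)-prop-1-enyl]phenyl}-1-(3,4,5-trimethoxyphenyl)propan-1-ol as a mixture of C1 epimers F2. Dess–Martin oxidation buffered with NaHCO3 gives (2R)-2-{2-chloro-4-methoxy-5-[(E)-prop-1-enyl]phenyl}-1-(3,4,5-trimethoxyphenyl)propan-1-one F3. Reduction with LiBH(s-Bu)3 in THF at −78 °C, under Felkin–Anh control with ring B as the large group on the α-carbon, should then favour the (1R,2R)-alcohol 15. C2 is thus set by substrate control in a hydride addition and not by the diol; the price is two α-aryl carbonyl compounds whose C3 centre must be kept from enolising by cold, neutral handling.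

**Step 5.** The most likely failure is sluggish borate formation between the ortho-chlorinated, partly zinc-bound aryl nucleophile 9 and 8. This would leave 8 exposed to chloride exchange, with partial loss of configuration at the future C3, and would waste 9.

Fallback, setting out from 4 and returning at 10: the aryl group is placed on boron first and the methyl-bearing carbon is delivered as a chiral carbenoid. 9 made from 4 is quenched with B(OMe)3 and hydrolysed to {2-chloro-4-methoxy-5-[(E)-prop-1-enyl]phenyl}boronic acid F4. This is condensed with 6 (MgSO4, Et2O) to (4R,5R)-2-{2-chloro-4-methoxy-5-[(E)-prop-1-enyl]phenyl}-4,5-dicyclohexyl-1,3,2-dioxaborolane F5. Ethyl N,N-diisopropylcarbamate is deprotonated with s-BuLi and (−)-sparteine in Et2O at −78 °C (removal of the pro-S hydrogen), F5 is added, and warming drives the 1,2-shift of the aryl group with loss of the carbamate and inversion at the carbenoid carbon. This lithiation–borylation should give 10 with the (R) centre fixed by the sparteine-bound carbenoid and not by the diol.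

**Step 8.** The most likely failure is β-hydride loss from the palladium alkoxide, which would oxidise C2 and reduce the aryl chloride, or slow oxidative addition into the chloride of an electron-rich ring.

Fallback, setting out from 15 and returning at 16: a metal-free aryne closure. With LiN(i-Pr)2 (3 equiv) in THF from −78 to 25 °C the hydroxyl is deprotonated and C7–H, flanked by chlorine and methoxy, is lithiated. Loss of chloride gives the lithium alkoxide of (1R,2R)-2-{2,3-didehydro-4-methoxy-5-[(E)-prop-1-enyl]phenyl}-1-(3,4,5-trimethoxyphenyl)propan-1-ol F6. The tethered alkoxide adds to C7a, the aryne carbon remote from the methoxy group, and protonation at C7 on work-up should give 16 without touching C2 or C3.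

**Step 3.** The most likely failure is acid-induced oligomerisation of the electron-rich styrene as it forms, or incomplete equilibration to the (E)-isomer.

Fallback, setting out from 2 and returning at 4: a Julia–Kocienski olefination of aldehyde 2 with 5-(ethylsulfonyl)-1-phenyl-1H-tetrazole and KN(SiMe3)2 in DME from −60 to 25 °C. The alkene is made under basic, kinetically (E)-selective conditions; carbinol 3 and the acid are bypassed and no new intermediate is isolated.

## Further compounds

F1 | step 6 | (2R)-2-{2-chloro-4-methoxy-5-[(E)-prop-1-enyl]phenyl}propanal | O=C[C@@H](c1cc(/C=C/C)c(OC)cc1Cl)C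
F2 | step 6 | (2R)-2-{2-chloro-4-methoxy-5-[(E)-prop-1-enyl]phenyl}-1-(3,4,5-trimethoxyphenyl)propan-1-ol, mixture of C1 epimers | OC(c1cc(OC)c(OC)c(OC)c1)[C@@H](c1cc(/C=C/C)c(OC)cc1Cl)C
F3 | step 6 | (2R)-2-{2-chloro-4-methoxy-5-[(E)-prop-1-enyl]phenyl}-1-(3,4,5-trimethoxyphenyl)propan-1-one | O=C(c1cc(OC)c(OC)c(OC)c1)[C@@H](c1cc(/C=C/C)c(OC)cc1Cl)C
F4 | step 5 | {2-chloro-4-methoxy-5-[(E)-prop-1-enyl]phenyl}boronic acid | C/C=C/c1cc(B(O)O)c(Cl)cc1OC
F5 | step 5 | (4R,5R)-2-{2-chloro-4-methoxy-5-[(E)-prop-1-enyl]phenyl}-4,5-dicyclohexyl-1,3,2-dioxaborolane | C/C=C/c1cc(B2O[C@H](C3CCCCC3)[C@@H](C3CCCCC3)O2)c(Cl)cc1OC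
F6 | step 8 | lithium alkoxide of (1R,2R)-2-{2,3-didehydro-4-methoxy-5-[(E)-prop-1-enyl]phenyl}-1-(3,4,5-trimethoxyphenyl)propan-1-ol (aryne, not isolated) | [Li]O[C@@H](c1cc(OC)c(OC)c(OC)c1)[C@@H](C1=CC(/C=C/C)=C(OC)C#C1)C
F0 | step 3 | none | none
A1 | alternative 1 | methyl (2R,3R)-5-bromo-6-methoxy-2-(3,4,5-trimethoxyphenyl)-2,3-dihydro-1-benzofuran-3-carboxylate | Brc1cc2c(cc1OC)O[C@@H](c1cc(OC)c(OC)c(OC)c1)[C@@H]2C(=O)OC
A2 | alternative 1 | (2R)-6-bromo-7-methoxy-2-(3,4,5-trimethoxyphenyl)chroman-4-one | O=C1C[C@H](c2cc(OC)c(OC)c(OC)c2)Oc2cc(OC)c(Br)cc21
A3 | alternative 2 | (2R,3R)-3-methyl-5-[(E)-prop-1-enyl]-2-(3,4,5-trimethoxyphenyl)-2,3-dihydro-1-benzofuran-6-ol | C/C=C/c1cc2c(cc1O)O[C@@H](c1cc(OC)c(OC)c(OC)c1)[C@@H]2C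
A4 | alternative 2 | (1R,2R,5E,7E)-3-diazo-1-(ethynyloxy)-2-methyl-1-(3,4,5-trimethoxyphenyl)nona-5,7-dien-4-one | C#CO[C@@H](c1cc(OC)c(OC)c(OC)c1)[C@H](C)C(=[N+]=[N-])C(=O)/C=C/C=C/C
A5 | alternative 3 | (2R,3R)-5-bromo-6-methoxy-3-methyl-2-(3,4,5-trimethoxyphenyl)-2,3-dihydro-1-benzofuran | Brc1cc2c(cc1OC)O[C@@H](c1cc(OC)c(OC)c(OC)c1)[C@@H]2C
A6 | alternative 3 | rac-4-bromo-5-methoxy-2-[1-(4-methylphenylsulfonyl)ethyl]phenol | CC(c1cc(Br)c(OC)cc1O)S(=O)(=O)c1ccc(C)cc1
A7 | alternative 3 | (2R,5R)-2,5-dimethyl-1-(3,4,5-trimethoxybenzyl)thiolan-1-ium tetrafluoroborate | C[C@@H]1CC[C@@H](C)[S+]1Cc1cc(OC)c(OC)c(OC)c1.F[B-](F)(F)F
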